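**Retrosynthetic overview**
1. Target 19 ⇒ reductive C-alkylation of hydroxyquinone 17 with lactol 15 (forms the C11–quinone bond and frees the C5 hydroxyl).
2. Lactol 15 ⇒ bridged γ-lactone 14, in which O5 and C11 are tied together across a trans-decalin.
3. Lactone 14 ⇒ key step: radical 6-endo cyclisation/lactonisation of α-bromo ester 12, which closes ring B (C9–C10) and the lactone ring (C5–O) in one operation; the C8 centre relays to C9, C10 and C5.
4. Bromo ester 12 ⇒ B-alkyl Suzuki union of enol triflate 8 (ring A, from 2,2-dimethylcyclohexanone) with pentenoate 5; C8 is set by asymmetric allylic alkylation.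
5. Ring order: ring A is bought; ring B and the lactone ring form together in step 7; the lactone ring is opened in the endgame; the quinone ring is bought.

Assumption: atom labels C1–C11 in the comments follow drimane numbering of the target (C4 = CMe2, C5 = C–OH, C8 = CHMe, C9 = quaternary carbon, C10 = ring-fusion CH, C11 = benzylic CH2; ring A = C1–C5/C10, ring B = C5–C10). Commercial E-enriched crotyl alcohol is used.

**Step 1**
Reactants: 1 (E)-but-2-en-1-ol
Product: 2 (E)-but-2-en-1-yl methyl carbonate
Conditions: ClCO2Me, pyridine, CH2Cl2, 0 °C → rt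
Reagents that add atoms: methyl chloroformate, COC(=O)Cl
Why: O-acylation of a primary allylic alcohol with a chloroformate (carbonate formation); no stereocentre is involved.

**Step 2**
Reactants: 2 (E)-but-2-en-1-yl methyl carbonate; 3 dimethyl 2-methylpropanedioate
Product: 4 dimethyl 2-[(2S)-but-3-en-2-yl]-2-methylpropanedioate
Conditions: [Ir(cod)Cl]2 (2 mol %), (Ra,R,R)-BINOL/bis(1-phenylethyl)amine phosphoramidite (4 mol %), TBD (8 mol %), THF, 25 → 50 °C (no added base)
Reagents that add atoms: none
Why: Asymmetric allylic alkylation with [Ir(cod)Cl]2/phosphoramidite (Helmchen–Hartwig type) attacks the methyl-bearing allyl terminus, so the branched product forms and the (Ra,R,R) ligand sets C8 as S (the ligand antipode would give R).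

**Step 3**
Reactants: 4 dimethyl 2-[(2S)-but-3-en-2-yl]-2-methylpropanedioate
Product: 5 methyl (3S)-2,3-dimethylpent-4-enoate
Conditions: LiCl, H2O, DMSO, 160 °C
Reagents that add atoms: none
Why: Krapcho dealkoxycarbonylation removes one ester by chloride attack on its methyl group and loss of CO2; C8 has no acidic hydrogen and is untouched, and the new C9 centre forms as a mixture that is erased in step 7.

**Step 4**
Reactants: 6 2,2-dimethylcyclohexan-1-one
Product: 8 6,6-dimethylcyclohex-1-en-1-yl trifluoromethanesulfonate, via lithium enolate 7 (not isolated)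
Conditions: LiN(i-Pr)2 (LDA), THF, −78 °C; PhNTf2, −78 °C → rt; aq. NH4Cl
Reagents that add atoms: N-phenylbis(trifluoromethanesulfonimide), O=S(=O)(N(c1ccccc1)S(=O)(=O)C(F)(F)F)C(F)(F)F
Why: The ketone can enolise only toward its CH2 group, so enolate O-triflation gives a single enol triflate.

**Step 5**
Reactants: 5 methyl (3S)-2,3-dimethylpent-4-enoate; 8 6,6-dimethylcyclohex-1-en-1-yl trifluoromethanesulfonate
Product: 10 methyl (3S)-5-(6,6-dimethylcyclohex-1-en-1-yl)-2,3-dimethylpentanoate, via alkyl-9-BBN borane 9 (not isolated)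
Conditions: 9-BBN, THF, 0 °C → rt; then 8, Pd(dppf)Cl2 (5 mol %), K3PO4, DMF–H2O, 60 °C
Reagents that add atoms: none
Why: Anti-Markovnikov hydroboration of the terminal alkene followed by B-alkyl Suzuki–Miyaura coupling with the enol triflate forms the C5–C6 bond; the ester and the C8 centre are spectators.

**Step 6**
Reactants: 10 methyl (3S)-5-(6,6-dimethylcyclohex-1-en-1-yl)-2,3-dimethylpentanoate
Product: 12 methyl (3S)-2-bromo-5-(6,6-dimethylcyclohex-1-en-1-yl)-2,3-dimethylpentanoate, via lithium ester enolate 11 (not isolated)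
Conditions: LiN(i-Pr)2 (LDA), THF, −78 °C; CBr4, −78 °C; aq. NH4Cl
Reagents that add atoms: tetrabromomethane, BrC(Br)(Br)Br
Why: Electrophilic bromination of the ester enolate gives the tertiary α-bromo ester; the C9 bromide is a mixture of epimers, which does not matter because C9 becomes a planar radical.

**Step 7 (key step)**
Reactants: 12 methyl (3S)-2-bromo-5-(6,6-dimethylcyclohex-1-en-1-yl)-2,3-dimethylpentanoate
Product: 14 (1S,2S,4aR,8aS)-4a-hydroxy-1,2,5,5-tetramethyldecahydronaphthalene-1-carboxylic acid 1,4a-lactone, via tertiary bromide 13 (not isolated)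
Conditions: fac-Ir(ppy)3 (1 mol %), MeCN, 450 nm LEDs, 25 °C; then 60 °C
Reagents that add atoms: none
Why: Proposed new method: photoreduction of the tertiary C–Br bond gives the α-ester radical at C9, which closes 6-endo onto the CH terminus C10 of the ring-A alkene (5-exo attack would need a bond to the fully substituted C5 next to CMe2) through a chair transition state with the C8 and C9 methyls equatorial and the smaller ester axial, and the tertiary C5 radical is trapped by bromine-atom transfer (13) or oxidation and then captured on the same face by the axial ester carbonyl with loss of CH3Br, so the single C8 centre sets C9, C10 and C5 (trans-decalin, O5 and C11 syn-diaxial); the closest known chemistry is Curran's atom-transfer cyclisation of α-halo esters with lactonisation of the γ-halo ester and Snider's 6-endo cyclisations of α-methyl α-ester radicals, which give the axial ester.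

**Step 8**
Reactants: 14 (1S,2S,4aR,8aS)-4a-hydroxy-1,2,5,5-tetramethyldecahydronaphthalene-1-carboxylic acid 1,4a-lactone
Product: 15 (1S,2S,4aR,8aS)-4a-hydroxy-1,2,5,5-tetramethyldecahydronaphthalene-1-carbaldehyde as its bridged lactol
Conditions: i-Bu2AlH (1.1 equiv), CH2Cl2, −78 °C; aq. potassium sodium tartrate
Reagents that add atoms: none
Why: Half-reduction of the hindered lactone by i-Bu2AlH stops at the aluminium hemiacetal at −78 °C and gives the lactol (masked C11 aldehyde plus C5 alcohol); C11 is an anomer mixture that is removed in step 10.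

**Step 9**
Reactants: 16 2,5-dimethoxy-1,4-benzoquinone
Product: 17 2-hydroxy-5-methoxy-1,4-benzoquinone
Conditions: NaOH (1.05 equiv), MeOH–H2O, 0 °C → rt; then HCl
Reagents that add atoms: sodium hydroxide, [Na+].[OH-]
Why: Addition–elimination of hydroxide on one vinylogous ester gives the monoanion, a vinylogous carboxylate that resists a second substitution, so hydrolysis stops at the mono-ether.

**Step 10**
Reactants: 15 lactol; 17 2-hydroxy-5-methoxy-1,4-benzoquinone
Product: 19 2-hydroxy-3-{[(1S,2S,4aR,8aS)-4a-hydroxy-1,2,5,5-tetramethyldecahydronaphthalen-1-yl]methyl}-5-methoxy-1,4-benzoquinone, via quinone methide 18 (not isolated)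
Conditions: L-proline (20 mol %), diethyl 2,6-dimethyl-1,4-dihydropyridine-3,5-dicarboxylate (1.3 equiv), CH2Cl2–EtOH, 40 °C; air work-up
Reagents that add atoms: none
Why: Three-component reductive alkylation (Ramachary type): the lactol reacts as its hydroxy-aldehyde in a Knoevenagel condensation at the nucleophilic C3 of the hydroxyquinone, and the Hantzsch ester reduces the alkylidene to the CH2 link; no stereocentre changes and the C5 alcohol is left free.

**Compound list**
1 | (E)-but-2-en-1-ol | C/C=C/CO | starting material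
2 | (E)-but-2-en-1-yl methyl carbonate | C/C=C/COC(=O)OC | intermediate
3 | dimethyl 2-methylpropanedioate | COC(=O)C(C)C(=O)OC | starting material
4 | dimethyl 2-[(2S)-but-3-en-2-yl]-2-methylpropanedioate | COC(=O)C(C)(C(=O)OC)[C@@H](C)C=C | intermediate
5 | methyl (3S)-2,3-dimethylpent-4-enoate (C2 epimers) | COC(=O)C(C)[C@@H](C)C=C | intermediate
6 | 2,2-dimethylcyclohexan-1-one | CC1(C)CCCCC1=O | starting material
7 | lithium 6,6-dimethylcyclohex-1-en-1-olate | [Li+].[O-]C1=CCCCC1(C)C | intermediate (not isolated)
8 | 6,6-dimethylcyclohex-1-en-1-yl trifluoromethanesulfonate | CC1(C)CCCC=C1OS(=O)(=O)C(F)(F)F | intermediate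
9 | methyl (3S)-5-(9-borabicyclo[3.3.1]nonan-9-yl)-2,3-dimethylpentanoate | COC(=O)C(C)[C@@H](C)CCB1C2CCCC1CCC2 | intermediate (not isolated)
10 | methyl (3S)-5-(6,6-dimethylcyclohex-1-en-1-yl)-2,3-dimethylpentanoate (C2 epimers) | COC(=O)C(C)[C@@H](C)CCC1=CCCCC1(C)C | intermediate
11 | lithium enolate of 10 | [Li+].[O-]C(OC)=C(C)[C@@H](C)CCC1=CCCCC1(C)C | intermediate (not isolated)
12 | methyl (3S)-2-bromo-5-(6,6-dimethylcyclohex-1-en-1-yl)-2,3-dimethylpentanoate (C2 epimers) | COC(=O)C(C)(Br)[C@@H](C)CCC1=CCCCC1(C)C | intermediate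
13 | methyl (1S,2S,8aS)-4a-bromo-1,2,5,5-tetramethyldecahydronaphthalene-1-carboxylate (C4a unassigned) | COC(=O)[C@@]1(C)[C@@H](C)CCC2(Br)[C@H]1CCCC2(C)C | intermediate (not isolated)
14 | (1S,2S,4aR,8aS)-4a-hydroxy-1,2,5,5-tetramethyldecahydronaphthalene-1-carboxylic acid 1,4a-lactone | O=C1[C@@]2(C)[C@@H](C)CC[C@@]3(O1)[C@H]2CCCC3(C)C | intermediate
15 | bridged lactol of (1S,2S,4aR,8aS)-4a-hydroxy-1,2,5,5-tetramethyldecahydronaphthalene-1-carbaldehyde (anomers) | OC1[C@@]2(C)[C@@H](C)CC[C@@]3(O1)[C@H]2CCCC3(C)C | intermediate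
16 | 2,5-dimethoxy-1,4-benzoquinone | COC1=CC(=O)C(OC)=CC1=O | starting material
17 | 2-hydroxy-5-methoxy-1,4-benzoquinone | COC1=CC(=O)C(O)=CC1=O | intermediate
18 | Knoevenagel adduct of 15 and 17 (3-alkylidene-5-methoxycyclohex-5-ene-1,2,4-trione) | COC1=CC(=O)C(=O)C(=C[C@@]2(C)[C@@H](C)CC[C@@]3(O)[C@H]2CCCC3(C)C)C1=O | intermediate (not isolated)
19 | 2-hydroxy-3-{[(1S,2S,4aR,8aS)-4a-hydroxy-1,2,5,5-tetramethyldecahydronaphthalen-1-yl]methyl}-5-methoxy-1,4-benzoquinone | COC1=CC(=O)C(O)=C(C[C@@]2(C)[C@@H](C)CC[C@@]3(O)[C@H]2CCCC3(C)C)C1=O | target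

**Totals**
Total step count: 10. Longest linear sequence: 8 (steps 1, 2, 3, 5, 6, 7, 8, 10).

**Steps most likely to fail**

Step 7. The tertiary radical may be reduced or eliminate before the 6-endo closure. The ester-axial preference at C9 is modest, so a C9-epimeric lactone is expected as a separable by-product. The C5 cation could also suffer a methyl shift from C4. The fallback replaces the radical closure by a stereospecific sigmatropic one; it sets out from 5 and 8 and comes back at 14. Aldehyde-selective Wacker oxidation of 5 (PdCl2(PhCN)2, CuCl2, AgNO2, O2, t-BuOH–MeNO2) gives methyl (3S)-2,3-dimethyl-5-oxopentanoate F1. Nozaki–Hiyama–Kishi coupling of F1 with 8 (CrCl2, NiCl2 cat., DMF), acid-promoted lactonisation and separation of the C6 epimers give the trans-4,6 δ-lactone (4S,6R)-6-(6,6-dimethylcyclohex-1-en-1-yl)-3,4-dimethyloxan-2-one F2. Its silyl ketene acetal (LDA, Me3SiCl/Et3N, THF, −78 °C, then toluene, 110 °C) undergoes the Danishefsky–Funk lactone-enolate Claisen ring contraction through the enforced boat transition state. This transfers the C6 chirality to C9 and C10 and gives, after aqueous work-up, (1S,2S,8aR)-1,2,5,5-tetramethyl-1,2,3,5,6,7,8,8a-octahydronaphthalene-1-carboxylic acid F3. Catalytic TfOH in CH2Cl2 then adds the acid across the C5=C6 alkene to give 14.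

Step 10. The aldehyde is neopentylic and locked in a bridged lactol, so the Knoevenagel condensation may be too slow. The fallback arylates C11 at the lactone oxidation level; it sets out from 14 and comes back at 19. 2,3,5,6-Tetramethoxyphenyllithium (from 1,2,4,5-tetramethoxybenzene and n-BuLi, THF, 0 °C) adds to 14 at −78 °C to give the cyclic aryl hemiketal F4. Ionic hydrogenation (Et3SiH, CF3CO2H, CH2Cl2, 0 °C) passes through the cyclic benzylic ether, is driven by the electron-rich arene, and gives (1S,2S,4aR,8aS)-1,2,5,5-tetramethyl-1-[(2,3,5,6-tetramethoxyphenyl)methyl]decahydronaphthalen-4a-ol F5. Oxidation with (NH4)2Ce(NO3)6 in MeCN–H2O at 0 °C gives the 2,5-dimethoxy-1,4-benzoquinone F6. Dilute NaOH in aqueous MeOH then hydrolyses the more hindered methoxy group next to the alkyl substituent to give 19.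

Step 2. The methyl-substituted malonate is a hindered nucleophile, and branched selectivity or ee may fall short. The fallback sets C8 by a sigmatropic route; it sets out from 1 and comes back at 5. Acylation of 1 with propanoyl chloride and pyridine gives (E)-but-2-en-1-yl propanoate F7. Corey's enantioselective Ireland–Claisen rearrangement (the enantiomer of the 2-bromo-4,5-diphenyl-1,3-bis(arylsulfonyl)-1,3,2-diazaborolidine that leads to the 3S acid, Et3N, toluene–hexane, −78 → 4 °C) gives (3S)-2,3-dimethylpent-4-enoic acid F8. Me3SiCHN2 in MeOH esterifies it to 5.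

**Further compounds**
F1 | step 7 | methyl (3S)-2,3-dimethyl-5-oxopentanoate | COC(=O)C(C)[C@@H](C)CC=O
F2 | step 7 | (4S,6R)-6-(6,6-dimethylcyclohex-1-en-1-yl)-3,4-dimethyloxan-2-one | O=C1O[C@H](C[C@H](C)C1C)C2=CCCCC2(C)C
F3 | step 7 | (1S,2S,8aR)-1,2,5,5-tetramethyl-1,2,3,5,6,7,8,8a-octahydronaphthalene-1-carboxylic acid | OC(=O)[C@@]1(C)[C@@H](C)CC=C2[C@H]1CCCC2(C)C
F4 | step 10 | cyclic hemiketal from addition of 2,3,5,6-tetramethoxyphenyllithium to the lactone carbonyl of 14 | OC1(c4c(OC)c(OC)cc(OC)c4OC)[C@@]2(C)[C@@H](C)CC[C@@]3(O1)[C@H]2CCCC3(C)C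
F5 | step 10 | (1S,2S,4aR,8aS)-1,2,5,5-tetramethyl-1-[(2,3,5,6-tetramethoxyphenyl)methyl]decahydronaphthalen-4a-ol | COc1cc(OC)c(OC)c(C[C@@]2(C)[C@@H](C)CC[C@@]3(O)[C@H]2CCCC3(C)C)c1OC
F6 | step 10 | 3-{[(1S,2S,4aR,8aS)-4a-hydroxy-1,2,5,5-tetramethyldecahydronaphthalen-1-yl]methyl}-2,5-dimethoxy-1,4-benzoquinone | COC1=CC(=O)C(OC)=C(C[C@@]2(C)[C@@H](C)CC[C@@]3(O)[C@H]2CCCC3(C)C)C1=O
F7 | step 2 | (E)-but-2-en-1-yl propanoate | CCC(=O)OC/C=C/C
F8 | step 2 | (3S)-2,3-dimethylpent-4-enoic acid | OC(=O)C(C)[C@@H](C)C=C
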